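**Retrosynthetic overview**
1. Target 16 ⇒ eleven-membered (2Z,4E,10E)-trienone bis-angelate 15 by a transannular crossed [2+2] photocycloaddition that makes both new cyclobutane C–C bonds. The cyclobutane, ring A (the bicyclo[3.1.1]heptenone) and the seven-membered ring are formed together, last.
2. 15 ⇒ macrocyclic triol 13 (site-selective bis-angeloylation) ⇒ acyclic ynone–alkene 11 by a ring-closing vinyl–vinyl C–C bond (iodide-relay Heck-type isomerisation). The eleven-membered carbocycle is the first ring formed.
3. 11 ⇒ Weinreb amide 9 + propynyl Grignard; 9 ⇒ aldehyde 6 + prenyl bromide (chelation-controlled reverse prenylation sets the third carbinol centre and the quaternary carbon).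
4. 6 ⇒ (−)-2,3-O-isopropylidene-D-erythronolactone 1, which supplies the two ester-bearing carbinol centres, by MeLi addition, Horner–Wadsworth–Emmons olefination and oxidation.

Assumption: the target SMILES is read as (1R,2R,3S,4R,5S,7S,8R) in the tricyclo[5.4.0.0(2,8)]undecane numbering used below, with both esters as angelates (Z).

**Step 1**
Reactants: 1 (−)-2,3-O-isopropylidene-D-erythronolactone; 2 methyllithium
Product: 3 (3aR,6aR)-2,2,4-trimethyltetrahydrofuro[3,4-d][1,3]dioxol-4-ol (1-deoxy-3,4-O-isopropylidene-D-erythro-pent-2-ulofuranose; anomer mixture)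
Conditions: MeLi (1.05 equiv), THF, −78 °C; then H2O
Reagents that add atoms: methyllithium, [Li]C
Why: Single 1,2-addition of an organolithium to the γ-lactone stops at the lithium hemiketal at −78 °C (lactone-to-lactol addition); both carbinol stereocentres are bought with D-erythronolactone and are not touched.

**Step 2**
Reactants: 3 lactol; 4 diethyl {2-[methoxy(methyl)amino]-2-oxoethyl}phosphonate
Product: 5 (2E)-3-[(4S,5R)-5-(hydroxymethyl)-2,2-dimethyl-1,3-dioxolan-4-yl]-N-methoxy-N-methylbut-2-enamide
Conditions: 4 (2.2 equiv), NaH (3.3 equiv), THF, 0 to 50 °C; then H2O; minor Z isomer removed on silica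
Reagents that add atoms: diethyl {2-[methoxy(methyl)amino]-2-oxoethyl}phosphonate, CCOP(=O)(CC(=O)N(C)OC)OCC
Why: Horner–Wadsworth–Emmons olefination of the methyl ketone that is in equilibrium with the hemiketal alkoxide gives the trisubstituted (E)-enamide with the amide trans to the bulky dioxolane, the β,β-disubstituted Weinreb enamide is too poor an acceptor for oxa-Michael closure by the freed alkoxide, and no stereocentre is formed.

**Step 3**
Reactants: 5 hydroxy enamide
Product: 6 (2E)-3-[(4S,5S)-5-formyl-2,2-dimethyl-1,3-dioxolan-4-yl]-N-methoxy-N-methylbut-2-enamide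
Conditions: Dess–Martin periodinane (1.3 equiv), CH2Cl2, 0 °C to rt; used crude
Reagents that add atoms: none
Why: Dess–Martin oxidation turns the primary alcohol into the aldehyde under non-basic conditions that do not epimerise the cis-dioxolane carbaldehyde.

**Step 4**
Reactants: 6 aldehyde; 7 prenyl bromide (1-bromo-3-methylbut-2-ene)
Product: 9 (2E,4S,5S,6S)-4,5,6-trihydroxy-N-methoxy-N,3,7,7-tetramethylnona-2,8-dienamide, via dihydroxy aldehyde 8 (not isolated)
Conditions: TFA/H2O (9:1), 0 °C, evaporate; then indium powder (2 equiv), 7 (2 equiv), THF/H2O (1:1), rt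
Reagents that add atoms: prenyl bromide, CC(C)=CCBr
Why: Aqueous acid removes the acetonide and the freed α,β-dihydroxy aldehyde undergoes a Barbier-type indium allylation in water in which prenylindium attacks through its γ-carbon (reverse prenylation, creating the quaternary carbon) on the five-membered indium chelate of the carbonyl and the free α-hydroxyl, which sets the new carbinol centre (6S) syn to its neighbour as in unprotected aldoses (Cram-chelate control).

**Step 5**
Reactants: 9 triol Weinreb amide; 10 prop-1-yn-1-ylmagnesium bromide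
Product: 11 (4S,5S,6S,7E)-4,5,6-trihydroxy-3,3,7-trimethyldodeca-1,7-dien-10-yn-9-one
Conditions: 10 (0.5 M in THF, 6 equiv), THF, 0 °C to rt; inverse quench into cold 1 M HCl
Reagents that add atoms: prop-1-yn-1-ylmagnesium bromide, CC#C[Mg]Br
Why: Weinreb ketone synthesis in which three equivalents of the alkynyl Grignard reagent are consumed by the hydroxyl groups and a further one gives a magnesium-chelated tetrahedral intermediate that cannot over-add, while the acidic inverse quench protonates the released N,O-dimethylhydroxylamine before it can add to the ynone; the stereocentres are untouched.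

**Step 6**
Reactants: 11 ynone triol
Product: 13 (2Z,4E,7S,8S,9S,10E)-7,8,9-trihydroxy-3,6,6,10-tetramethylcycloundeca-2,4,10-trien-1-one, via (Z)-iodoenone 12 (not isolated)
Conditions: Pd(OAc)2 (10 mol %), tri(2-furyl)phosphine (30 mol %), LiI (30 mol %), AcOH (5 equiv), NaOAc (2 equiv), MeCN, 60 °C, slow addition to 1 mM
Reagents that add atoms: none
Why: Proposed new method: iodide-relay formal hydroalkenylation of an ynone by a tethered alkene, in which iodide and acetic acid add anti across the ynone to give the (Z)-β-iodoenone, zerovalent palladium inserts into the C–I bond, the vinylpalladium closes the eleven-membered ring by carbopalladation of the terminal carbon of the neopentyl vinyl group (Mizoroki–Heck macrocyclisation), β-hydride elimination can only give the (E)-disubstituted alkene because the neighbouring carbon is quaternary, and acetate returns proton and iodide from H–Pd–I so that both are catalytic and the substrate is simply isomerised; the Z geometry fixed in the iodide addition holds the new diene and the second enone on the same side of the ketone, no stereocentre is formed, and the closest known chemistry is the two-pot NaI/AcOH hydroiodination of ynones followed by an intramolecular Heck reaction.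

**Step 7**
Reactants: 13 macrocyclic triol; 14 angelic acid ((2Z)-2-methylbut-2-enoic acid)
Product: 15 (2Z,4E,7S,8R,9S,10E)-7-hydroxy-3,6,6,10-tetramethyl-8,9-bis[(2Z)-2-methylbut-2-enoyloxy]cycloundeca-2,4,10-trien-1-one
Conditions: 14 (2.4 equiv), 2,4,6-trichlorobenzoyl chloride (2.4 equiv), Et3N (5 equiv), toluene, rt; then 13, 75 °C
Reagents that add atoms: angelic acid, C/C=C(/C)C(=O)O
Why: Mixed-anhydride (Yamaguchi-type) esterification run without DMAP keeps the angelate Z geometry, and the allylic hydroxyl and its neighbour are acylated while the neopentyl hydroxyl next to the gem-dimethyl carbon stays free; no stereocentre is changed.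

**Step 8**
Reactants: 15 macrocyclic bis-angelate
Product: 16 (1R,2R,3S,4R,5S,7S,8R)-5-hydroxy-2,6,6,9-tetramethyl-11-oxotricyclo[5.4.0.0(2,8)]undec-9-ene-3,4-diyl bis[(2Z)-2-methylbut-2-enoate] (CNP0336239.1)
Conditions: [Ir(dF(CF3)ppy)2(dtbbpy)]PF6 (1 mol %), degassed MeCN (2 mM), 450 nm LEDs, rt
Reagents that add atoms: none
Why: Triplet energy transfer from the iridium sensitiser to the cross-conjugated trienone (the angelates and the product enone lie higher in triplet energy and are not excited) triggers a transannular crossed enone–alkene [2+2] photocycloaddition in which the δ-carbon of the dienone bonds to the α-carbon of the second enone and the allyl/tertiary 1,4-biradical closes, forming the cyclobutane, ring A and the seven-membered ring at once; the two bridges can only span opposite faces of the cyclobutane and the enone carbon is attacked anti to the allylic C–O bond, so the existing carbinol centres set the four new stereocentres as 1R,2R,7S,8R.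

**Compound list**
1 | (−)-2,3-O-isopropylidene-D-erythronolactone, (3aR,6aR)-2,2-dimethyldihydrofuro[3,4-d][1,3]dioxol-4(3aH)-one | CC1(C)O[C@@H]2COC(=O)[C@@H]2O1 | starting material
2 | methyllithium | [Li]C | starting material
3 | (3aR,6aR)-2,2,4-trimethyltetrahydrofuro[3,4-d][1,3]dioxol-4-ol (anomer mixture) | CC1(C)O[C@@H]2COC(C)(O)[C@@H]2O1 | intermediate
4 | diethyl {2-[methoxy(methyl)amino]-2-oxoethyl}phosphonate | CCOP(=O)(CC(=O)N(C)OC)OCC | starting material
5 | (2E)-3-[(4S,5R)-5-(hydroxymethyl)-2,2-dimethyl-1,3-dioxolan-4-yl]-N-methoxy-N-methylbut-2-enamide | CON(C)C(=O)/C=C(\C)[C@@H]1OC(C)(C)O[C@@H]1CO | intermediate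
6 | (2E)-3-[(4S,5S)-5-formyl-2,2-dimethyl-1,3-dioxolan-4-yl]-N-methoxy-N-methylbut-2-enamide | CON(C)C(=O)/C=C(\C)[C@@H]1OC(C)(C)O[C@@H]1C=O | intermediate
7 | prenyl bromide (1-bromo-3-methylbut-2-ene) | CC(C)=CCBr | starting material
8 | (2E,4S,5S)-4,5-dihydroxy-N-methoxy-N,3-dimethyl-6-oxohex-2-enamide (dihydroxy aldehyde; hydrated in water) | CON(C)C(=O)/C=C(\C)[C@H](O)[C@H](O)C=O | intermediate
9 | (2E,4S,5S,6S)-4,5,6-trihydroxy-N-methoxy-N,3,7,7-tetramethylnona-2,8-dienamide | CON(C)C(=O)/C=C(\C)[C@H](O)[C@H](O)[C@@H](O)C(C)(C)C=C | intermediate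
10 | prop-1-yn-1-ylmagnesium bromide | CC#C[Mg]Br | starting material
11 | (4S,5S,6S,7E)-4,5,6-trihydroxy-3,3,7-trimethyldodeca-1,7-dien-10-yn-9-one | CC#CC(=O)/C=C(\C)[C@H](O)[C@H](O)[C@@H](O)C(C)(C)C=C | intermediate
12 | (4S,5S,6S,7E,10Z)-4,5,6-trihydroxy-11-iodo-3,3,7-trimethyldodeca-1,7,10-trien-9-one | C/C(I)=C/C(=O)/C=C(\C)[C@H](O)[C@H](O)[C@@H](O)C(C)(C)C=C | intermediate
13 | (2Z,4E,7S,8S,9S,10E)-7,8,9-trihydroxy-3,6,6,10-tetramethylcycloundeca-2,4,10-trien-1-one | O=C1/C=C(\C)[C@H](O)[C@H](O)[C@@H](O)C(C)(C)/C=C/C(C)=C\1 | intermediate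
14 | angelic acid, (2Z)-2-methylbut-2-enoic acid | C/C=C(/C)C(=O)O | starting material
15 | (2Z,4E,7S,8R,9S,10E)-7-hydroxy-3,6,6,10-tetramethyl-8,9-bis[(2Z)-2-methylbut-2-enoyloxy]cycloundeca-2,4,10-trien-1-one | O=C1/C=C(\C)[C@H](OC(=O)/C(C)=C\C)[C@H](OC(=O)/C(C)=C\C)[C@@H](O)C(C)(C)/C=C/C(C)=C\1 | intermediate
16 | (1R,2R,3S,4R,5S,7S,8R)-5-hydroxy-2,6,6,9-tetramethyl-11-oxotricyclo[5.4.0.0(2,8)]undec-9-ene-3,4-diyl bis[(2Z)-2-methylbut-2-enoate] | C/C=C(/C)C(=O)O[C@@H]1[C@@H](O)C(C)(C)[C@@H]2[C@H]3C(=O)C=C(C)[C@@H]2[C@@]3(C)[C@@H]1OC(=O)/C(C)=C\C | target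

**Step count and risks**
Total steps: 8. Longest linear sequence: 8 (fully linear from 1).

The three steps most likely to fail:

Step 4. The chelate-controlled addition to the unprotected, hydrated dihydroxy aldehyde may be slow with the bulky prenyl reagent, or less than clean in its syn selectivity. The fallback sets out from 6 and comes back at 9. The acetonide is kept and 6 is prenylated directly (prenyl bromide, indium powder, DMF), which gives mainly the Felkin product, the (1R)-configured homoallylic alcohol acetonide F1, together with its epimer. The mixture is oxidised with Dess–Martin periodinane to the single β,γ-unsaturated ketone acetonide F2. Reduction with NaBH4 in MeOH at −40 °C, where hydride is delivered anti to the dioxolane C–O bond of this neopentyl-type ketone (Felkin–Anh), gives the (1S)-configured alcohol acetonide F3. TFA/H2O then cleaves the acetonide and gives triol 9.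

Step 6 (the proposed new method). Iodide turnover may be slow at high dilution, or H–Pd species may hydropalladate the ynone with the wrong regiochemistry or cyclise 5-endo onto the enone. The fallback uses established reactions, sets out from 11 and comes back at 13. The ynone is hydroiodinated with stoichiometric NaI in AcOH and the (Z)-iodoenone 12 is isolated. Stille coupling with tributyl(vinyl)stannane (Pd2(dba)3, AsPh3, NMP, rt) gives the (3Z,6E)-tetraenone triol F4. Ring-closing metathesis of its two terminal vinyl groups (second-generation Grubbs catalyst, toluene, 1 mM, 80 °C) closes the ring at the disubstituted alkene instead of the vinyl–vinyl single bond and gives 13. A 4Z isomer, if formed, is carried on, because sensitisation in step 8 equilibrates the alkene geometries.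

Step 8. The cycloaddition has not been run on this ring; it may give the parallel instead of the crossed adduct or the other cyclobutane diastereomer, and the product may undergo secondary photochemistry. The fallback sets out from 15 and comes back at 16. The free hydroxyl is capped (TESOTf, 2,6-lutidine) to give the 7-O-triethylsilyl ether of 15 F5, so that no OH···O=C hydrogen bond folds the tether and the bulky group is forced outward. F5 is irradiated directly (366 nm, Pyrex, degassed cyclohexane), the classical way transannular enone–alkene cycloadditions of humulane-type macrocycles are run, to give the 5-O-triethylsilyl ether of 16 F6. HF·pyridine removes the silyl group and gives 16.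

**Further compounds**
F1 | step 4 | (2E)-3-{(4S,5R)-5-[(1R)-1-hydroxy-2,2-dimethylbut-3-en-1-yl]-2,2-dimethyl-1,3-dioxolan-4-yl}-N-methoxy-N-methylbut-2-enamide | CON(C)C(=O)/C=C(\C)[C@@H]1OC(C)(C)O[C@@H]1[C@H](O)C(C)(C)C=C
F2 | step 4 | (2E)-3-[(4S,5S)-5-(2,2-dimethylbut-3-enoyl)-2,2-dimethyl-1,3-dioxolan-4-yl]-N-methoxy-N-methylbut-2-enamide | CON(C)C(=O)/C=C(\C)[C@@H]1OC(C)(C)O[C@@H]1C(=O)C(C)(C)C=C
F3 | step 4 | (2E)-3-{(4S,5R)-5-[(1S)-1-hydroxy-2,2-dimethylbut-3-en-1-yl]-2,2-dimethyl-1,3-dioxolan-4-yl}-N-methoxy-N-methylbut-2-enamide | CON(C)C(=O)/C=C(\C)[C@@H]1OC(C)(C)O[C@@H]1[C@@H](O)C(C)(C)C=C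
F4 | step 6 | (3Z,6E,8S,9S,10S)-8,9,10-trihydroxy-3,7,11,11-tetramethyltrideca-1,3,6,12-tetraen-5-one | C=C/C(C)=C\C(=O)/C=C(\C)[C@H](O)[C@H](O)[C@@H](O)C(C)(C)C=C
F5 | step 8 | 7-O-triethylsilyl ether of 15 | O=C1/C=C(\C)[C@H](OC(=O)/C(C)=C\C)[C@H](OC(=O)/C(C)=C\C)[C@@H](O[Si](CC)(CC)CC)C(C)(C)/C=C/C(C)=C\1
F6 | step 8 | 5-O-triethylsilyl ether of 16 | C/C=C(/C)C(=O)O[C@@H]1[C@@H](O[Si](CC)(CC)CC)C(C)(C)[C@@H]2[C@H]3C(=O)C=C(C)[C@@H]2[C@@]3(C)[C@@H]1OC(=O)/C(C)=C\C
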